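**Plan**

1. Retrosynthesis: after the three silyl groups are removed, ring A is cut at four bonds at once (C8–C8a, C4a–C5, C5–C6, C7–C8). This leaves a 5-aryl-4-pyranone with a diazoacetyl group on its C2 and a silyl ynol ether that carries the side chain.
2. Enabling feature: ring A is a pentasubstituted benzene with oxygen on C5, C7 and C8a, the chain on C6 and the C4 carbonyl on C4a. A vinylketene–ynol ether benzannulation gives exactly this pattern when the C2=C3 bond of a finished ring C (future C8a=C4a) serves as the vinyl unit.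
3. Pyranone half: kojic acid supplies ring C; ring B is attached by Suzuki coupling at the enol triflate, then CH2OH is taken to CO2H and to COCHN2.
4. Alkyne half: prenyl acetate gives the E allylic alcohol, then the allylic bromide, the skipped enyne, the ynolate and the silyl ynol ether.
5. Forward order of rings: C (bought), B (coupled), A (closed last, with the chain already in place); one global desilylation ends the route.
6. Stereochemistry: there is no stereocentre; the E trisubstituted alkene is set by the SeO2 oxidation of prenyl acetate and is not touched afterwards.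

Key step: step 13

Assumption: the pinacol ester of 4-hydroxyphenylboronic acid is used instead of the free boronic acid because its phenol silylates cleanly, and diazomethane is used as a freshly prepared ethereal solution.

**Route**

Step 1
Reactants: 1 kojic acid (5-hydroxy-2-(hydroxymethyl)-4H-pyran-4-one)
Product: 2 6-(hydroxymethyl)-4-oxo-4H-pyran-3-yl trifluoromethanesulfonate
Conditions: PhNTf2, Et3N, DMF, 0 °C to rt
Reagents that add atoms: N-phenylbis(trifluoromethanesulfonimide), O=S(=O)(N(c1ccccc1)S(=O)(=O)C(F)(F)F)C(F)(F)F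
Why: Chemoselective O-sulfonylation, in which the acidic enolic 5-OH is deprotonated by Et3N and captured by the mild triflyl donor PhNTf2, which should leave the neutral primary alcohol alone.

Step 2
Reactants: 3 4-(4,4,5,5-tetramethyl-1,3,2-dioxaborolan-2-yl)phenol
Product: 4 triisopropyl[4-(4,4,5,5-tetramethyl-1,3,2-dioxaborolan-2-yl)phenoxy]silane
Conditions: i-Pr3SiCl, imidazole, DMF, rt
Reagents that add atoms: chlorotriisopropylsilane, CC(C)[Si](Cl)(C(C)C)C(C)C
Why: Standard silylation of a phenol with a silyl chloride and imidazole; the pinacol boronate is inert, and the bulky aryl silyl ether is chosen to survive the aqueous base, oxidation and acid chloride formation that follow.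

Step 3
Reactants: 2 6-(hydroxymethyl)-4-oxo-4H-pyran-3-yl trifluoromethanesulfonate; 4 triisopropyl[4-(4,4,5,5-tetramethyl-1,3,2-dioxaborolan-2-yl)phenoxy]silane
Product: 5 2-(hydroxymethyl)-5-[4-(triisopropylsilyloxy)phenyl]-4H-pyran-4-one
Conditions: Pd(dppf)Cl2 (cat.), K3PO4, 1,4-dioxane/H2O, 70 °C
Reagents that add atoms: none
Why: Suzuki–Miyaura coupling of an electron-poor enol triflate with an aryl pinacol boronate forms the bond between ring C and ring B (C3–C1' of the isoflavone), and the free primary alcohol and the aryl silyl ether tolerate the mild phosphate base.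

Step 4
Reactants: 5 2-(hydroxymethyl)-5-[4-(triisopropylsilyloxy)phenyl]-4H-pyran-4-one
Product: 7 4-oxo-5-[4-(triisopropylsilyloxy)phenyl]-4H-pyran-2-carboxylic acid, via pyranone aldehyde 6 (not isolated)
Conditions: TEMPO (cat.), PhI(OAc)2, MeCN/H2O, rt
Reagents that add atoms: water, O
Why: Oxoammonium (TEMPO) oxidation with PhI(OAc)2 as terminal oxidant takes the alcohol to the aldehyde, whose hydrate is oxidised on to the acid in the aqueous medium, without touching the pyranone or the silyl ether.

Step 5
Reactants: 7 4-oxo-5-[4-(triisopropylsilyloxy)phenyl]-4H-pyran-2-carboxylic acid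
Product: 9 2-(2-diazoacetyl)-5-[4-(triisopropylsilyloxy)phenyl]-4H-pyran-4-one, via acid chloride 8 (not isolated)
Conditions: (COCl)2, DMF (cat.), CH2Cl2, 0 °C to rt; evaporate; CH2N2 (excess), Et2O/THF, 0 °C
Reagents that add atoms: diazomethane, C=[N+]=[N-]
Why: Acid chloride formation followed by acylation of diazomethane (first stage of the Arndt–Eistert sequence); a second equivalent of diazomethane takes up the HCl, and acylation at 0 °C is expected to outpace dipolar cycloaddition to the pyranone double bonds.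

Step 6
Reactants: 10 prenyl acetate (3-methylbut-2-en-1-yl acetate)
Product: 11 (E)-4-hydroxy-3-methylbut-2-en-1-yl acetate
Conditions: SeO2 (cat.), t-BuOOH, salicylic acid (cat.), CH2Cl2, rt
Reagents that add atoms: tert-butyl hydroperoxide, CC(C)(C)OO (net oxygen source; SeO2, O=[Se]=O, is the catalytic carrier)
Why: Allylic oxidation with SeO2 (ene reaction, then [2,3]-sigmatropic shift) attacks the methyl group trans to the acetoxymethyl arm at the more substituted alkene terminus, which sets the E geometry of the new allylic alcohol.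

Step 7
Reactants: 11 (E)-4-hydroxy-3-methylbut-2-en-1-yl acetate
Product: 12 (E)-4-(tert-butyldimethylsilyloxy)-3-methylbut-2-en-1-yl acetate
Conditions: t-BuMe2SiCl, imidazole, CH2Cl2, 0 °C to rt
Reagents that add atoms: tert-butylchlorodimethylsilane, CC(C)(C)[Si](C)(C)Cl
Why: Standard silylation of a primary alcohol with a silyl chloride and imidazole, which leaves the acetate and the alkene untouched.

Step 8
Reactants: 12 (E)-4-(tert-butyldimethylsilyloxy)-3-methylbut-2-en-1-yl acetate
Product: 13 (E)-4-(tert-butyldimethylsilyloxy)-3-methylbut-2-en-1-ol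
Conditions: K2CO3 (cat.), MeOH, 0 °C
Reagents that add atoms: none
Why: Base-catalysed transesterification (methanolysis) removes the acetate, while the primary silyl ether and the alkene are stable to K2CO3 in methanol.

Step 9
Reactants: 13 (E)-4-(tert-butyldimethylsilyloxy)-3-methylbut-2-en-1-ol
Product: 14 (E)-1-bromo-4-(tert-butyldimethylsilyloxy)-3-methylbut-2-ene
Conditions: CBr4, PPh3, CH2Cl2, 0 °C
Reagents that add atoms: carbon tetrabromide, BrC(Br)(Br)Br
Why: The Appel reaction converts the primary allylic alcohol into the bromide under neutral conditions by SN2 displacement at the primary carbon, so the alkene geometry and the silyl ether are kept.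

Step 10
Reactants: 14 (E)-1-bromo-4-(tert-butyldimethylsilyloxy)-3-methylbut-2-ene; 15 ethynyltrimethylsilane
Product: 16 (E)-6-(tert-butyldimethylsilyloxy)-5-methyl-1-(trimethylsilyl)hex-4-en-1-yne
Conditions: CuI (cat.), n-Bu4NCl (cat.), K2CO3, DMF, rt
Reagents that add atoms: none
Why: Copper-catalysed coupling of a terminal alkyne with an allylic halide under carbonate and phase-transfer conditions; the copper acetylide substitutes the primary bromide directly because the other allyl terminus is fully substituted, which gives the skipped enyne with the E alkene intact.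

Step 11
Reactants: 16 (E)-6-(tert-butyldimethylsilyloxy)-5-methyl-1-(trimethylsilyl)hex-4-en-1-yne
Product: 17 (E)-6-(tert-butyldimethylsilyloxy)-5-methylhex-4-en-1-yne
Conditions: K2CO3 (cat.), MeOH, 0 °C to rt
Reagents that add atoms: none
Why: Methanolysis of the alkynyl C–Si bond (protodesilylation) frees the terminal alkyne; the silyl ether is stable, and a short, cold treatment should limit prototropic isomerisation of the 1,4-enyne.

Step 12
Reactants: 17 (E)-6-(tert-butyldimethylsilyloxy)-5-methylhex-4-en-1-yne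
Product: 20 (E)-6-(tert-butyldimethylsilyloxy)-5-methyl-1-(triisopropylsilyloxy)hex-4-en-1-yne, via lithium acetylide 18 (not isolated), via lithium ynolate 19 (not isolated)
Conditions: LiN(SiMe3)2, t-BuOOH, THF, −78 to 0 °C; then i-Pr3SiOTf, −78 °C to rt
Reagents that add atoms: tert-butyl hydroperoxide, CC(C)(C)OO; triisopropylsilyl trifluoromethanesulfonate, CC(C)[Si](OS(=O)(=O)C(F)(F)F)(C(C)C)C(C)C
Why: Electrophilic oxygenation of the lithium acetylide by lithium tert-butyl peroxide gives the lithium ynolate, which the bulky silyl triflate silylates on oxygen to the silyl ynol ether; LiN(SiMe3)2 is basic enough for the alkyne C–H but not for the doubly activated CH2.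

Step 13
Reactants: 9 2-(2-diazoacetyl)-5-[4-(triisopropylsilyloxy)phenyl]-4H-pyran-4-one; 20 (E)-6-(tert-butyldimethylsilyloxy)-5-methyl-1-(triisopropylsilyloxy)hex-4-en-1-yne
Product: 25 6-[(E)-4-(tert-butyldimethylsilyloxy)-3-methylbut-2-enyl]-5-hydroxy-7-(triisopropylsilyloxy)-3-[4-(triisopropylsilyloxy)phenyl]-4H-chromen-4-one, via pyranyl ketene 21 (not isolated), via cyclobutenone 22 (not isolated), via dienylketene 23 (not isolated), via cyclohexadienone 24 (not isolated)
Conditions: hν (violet LED, 405 nm), degassed ClCH2CH2Cl, rt; then 80 °C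
Reagents that add atoms: none
Why: Proposed new method: light absorbed in the weak long-wavelength band of the diazo ketone expels N2 and triggers a Wolff rearrangement in which pyranone C2 migrates to the diazo carbon (C8–C8a), giving ketene 21 whose vinyl unit is the pyranone C2=C3 bond; [2+2] cycloaddition with the ynol ether (C5–C6 and C7–C8) gives cyclobutenone 22, reversible 4π electrocyclic opening gives dienylketene 23, and 6π electrocyclisation onto pyranone C3 (C4a–C5) followed by enolisation of dienone 24 gives the phenol. The closest known reaction is the Danheiser benzannulation of aryl, heteroaryl and vinyl α-diazo ketones with siloxyalkynes; a 4-pyranone has not served as the vinyl component, but its C2=C3 bond is less aromatic than the furan, thiophene and benzene rings that do take part, and aromatisation of ring A together with the hydrogen bond from the new 5-OH to the C4 carbonyl should pull the cascade forward. Ring A, the only ring closed, forms by thermal disrotatory 6π electrocyclisation of the dienylketene to a six-membered carbocycle. No stereocentre results, because the sp3 carbons of 22 and 24 are transient and vanish on ring opening and tautomerisation. The regiochemistry requires the chain-bearing alkyne carbon to bond to the ketene carbonyl carbon, which the polarisation of the ynol ether (nucleophilic at the carbon remote from oxygen) secures, and closure can reach only pyranone C3 because the other neighbour of C2 is the ring oxygen, so the chain must end on C6 and never on C8. The chemoselectivity requires the light to spare the pyranone chromophore and the unconjugated E alkene, which violet irradiation below the energy of their absorptions should secure.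

Step 14
Reactants: 25 6-[(E)-4-(tert-butyldimethylsilyloxy)-3-methylbut-2-enyl]-5-hydroxy-7-(triisopropylsilyloxy)-3-[4-(triisopropylsilyloxy)phenyl]-4H-chromen-4-one
Product: 26 5,7-dihydroxy-3-(4-hydroxyphenyl)-6-[(E)-4-hydroxy-3-methylbut-2-enyl]-4H-chromen-4-one (EANPDB:LEGU_00416)
Conditions: n-Bu4NF, AcOH, THF, 0 °C to rt
Reagents that add atoms: none
Why: Fluoride-mediated desilylation cleaves the two aryl silyl ethers and the primary silyl ether in one operation, and buffering with acetic acid protects the base-sensitive ring C and the E allylic alcohol.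

**Compound list**

1 | kojic acid, 5-hydroxy-2-(hydroxymethyl)-4H-pyran-4-one | OCc1cc(=O)c(O)co1 | starting material
2 | 6-(hydroxymethyl)-4-oxo-4H-pyran-3-yl trifluoromethanesulfonate | OCc1cc(=O)c(OS(=O)(=O)C(F)(F)F)co1 | intermediate
3 | 4-(4,4,5,5-tetramethyl-1,3,2-dioxaborolan-2-yl)phenol | CC1(C)OB(c2ccc(O)cc2)OC1(C)C | starting material
4 | triisopropyl[4-(4,4,5,5-tetramethyl-1,3,2-dioxaborolan-2-yl)phenoxy]silane | CC(C)[Si](Oc1ccc(B2OC(C)(C)C(C)(C)O2)cc1)(C(C)C)C(C)C | intermediate
5 | 2-(hydroxymethyl)-5-[4-(triisopropylsilyloxy)phenyl]-4H-pyran-4-one | OCc1cc(=O)c(-c2ccc(O[Si](C(C)C)(C(C)C)C(C)C)cc2)co1 | intermediate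
6 | 4-oxo-5-[4-(triisopropylsilyloxy)phenyl]-4H-pyran-2-carbaldehyde | O=Cc1cc(=O)c(-c2ccc(O[Si](C(C)C)(C(C)C)C(C)C)cc2)co1 | intermediate
7 | 4-oxo-5-[4-(triisopropylsilyloxy)phenyl]-4H-pyran-2-carboxylic acid | OC(=O)c1cc(=O)c(-c2ccc(O[Si](C(C)C)(C(C)C)C(C)C)cc2)co1 | intermediate
8 | 4-oxo-5-[4-(triisopropylsilyloxy)phenyl]-4H-pyran-2-carbonyl chloride | ClC(=O)c1cc(=O)c(-c2ccc(O[Si](C(C)C)(C(C)C)C(C)C)cc2)co1 | intermediate
9 | 2-(2-diazoacetyl)-5-[4-(triisopropylsilyloxy)phenyl]-4H-pyran-4-one | [N-]=[N+]=CC(=O)c1cc(=O)c(-c2ccc(O[Si](C(C)C)(C(C)C)C(C)C)cc2)co1 | intermediate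
10 | prenyl acetate, 3-methylbut-2-en-1-yl acetate | CC(C)=CCOC(C)=O | starting material
11 | (E)-4-hydroxy-3-methylbut-2-en-1-yl acetate | C/C(=C\COC(C)=O)CO | intermediate
12 | (E)-4-(tert-butyldimethylsilyloxy)-3-methylbut-2-en-1-yl acetate | C/C(=C\COC(C)=O)CO[Si](C)(C)C(C)(C)C | intermediate
13 | (E)-4-(tert-butyldimethylsilyloxy)-3-methylbut-2-en-1-ol | C/C(=C\CO)CO[Si](C)(C)C(C)(C)C | intermediate
14 | (E)-1-bromo-4-(tert-butyldimethylsilyloxy)-3-methylbut-2-ene | C/C(=C\CBr)CO[Si](C)(C)C(C)(C)C | intermediate
15 | ethynyltrimethylsilane | C#C[Si](C)(C)C | starting material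
16 | (E)-6-(tert-butyldimethylsilyloxy)-5-methyl-1-(trimethylsilyl)hex-4-en-1-yne | C/C(=C\CC#C[Si](C)(C)C)CO[Si](C)(C)C(C)(C)C | intermediate
17 | (E)-6-(tert-butyldimethylsilyloxy)-5-methylhex-4-en-1-yne | C/C(=C\CC#C)CO[Si](C)(C)C(C)(C)C | intermediate
18 | lithium (E)-6-(tert-butyldimethylsilyloxy)-5-methylhex-4-en-1-yn-1-ide | C/C(=C\CC#[C-])CO[Si](C)(C)C(C)(C)C.[Li+] | intermediate
19 | lithium (E)-6-(tert-butyldimethylsilyloxy)-5-methylhex-4-en-1-yn-1-olate | C/C(=C\CC#C[O-])CO[Si](C)(C)C(C)(C)C.[Li+] | intermediate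
20 | (E)-6-(tert-butyldimethylsilyloxy)-5-methyl-1-(triisopropylsilyloxy)hex-4-en-1-yne | C/C(=C\CC#CO[Si](C(C)C)(C(C)C)C(C)C)CO[Si](C)(C)C(C)(C)C | intermediate
21 | 2-(2-oxoethenyl)-5-[4-(triisopropylsilyloxy)phenyl]-4H-pyran-4-one (pyranyl ketene) | O=C=Cc1cc(=O)c(-c2ccc(O[Si](C(C)C)(C(C)C)C(C)C)cc2)co1 | intermediate
22 | 2-[(E)-4-(tert-butyldimethylsilyloxy)-3-methylbut-2-enyl]-4-{4-oxo-5-[4-(triisopropylsilyloxy)phenyl]-4H-pyran-2-yl}-3-(triisopropylsilyloxy)cyclobut-2-en-1-one (racemic) | O=C1C(C/C=C(\C)CO[Si](C)(C)C(C)(C)C)=C(O[Si](C(C)C)(C(C)C)C(C)C)C1c1cc(=O)c(-c2ccc(O[Si](C(C)C)(C(C)C)C(C)C)cc2)co1 | intermediate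
23 | dienylketene: 2-{3-[(E)-4-(tert-butyldimethylsilyloxy)-3-methylbut-2-enyl]-4-oxo-2-(triisopropylsilyloxy)buta-1,3-dienyl}-5-[4-(triisopropylsilyloxy)phenyl]-4H-pyran-4-one (central alkene geometry not fixed) | O=C=C(C/C=C(\C)CO[Si](C)(C)C(C)(C)C)C(O[Si](C(C)C)(C(C)C)C(C)C)=Cc1cc(=O)c(-c2ccc(O[Si](C(C)C)(C(C)C)C(C)C)cc2)co1 | intermediate
24 | 6-[(E)-4-(tert-butyldimethylsilyloxy)-3-methylbut-2-enyl]-7-(triisopropylsilyloxy)-3-[4-(triisopropylsilyloxy)phenyl]-4aH-chromene-4,5-dione (racemic keto tautomer of 25) | O=C1C(C/C=C(\C)CO[Si](C)(C)C(C)(C)C)=C(O[Si](C(C)C)(C(C)C)C(C)C)C=C2OC=C(c3ccc(O[Si](C(C)C)(C(C)C)C(C)C)cc3)C(=O)C12 | intermediate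
25 | 6-[(E)-4-(tert-butyldimethylsilyloxy)-3-methylbut-2-enyl]-5-hydroxy-7-(triisopropylsilyloxy)-3-[4-(triisopropylsilyloxy)phenyl]-4H-chromen-4-one | C/C(=C\Cc1c(O)c2c(=O)c(-c3ccc(O[Si](C(C)C)(C(C)C)C(C)C)cc3)coc2cc1O[Si](C(C)C)(C(C)C)C(C)C)CO[Si](C)(C)C(C)(C)C | intermediate
26 | 5,7-dihydroxy-3-(4-hydroxyphenyl)-6-[(E)-4-hydroxy-3-methylbut-2-enyl]-4H-chromen-4-one | C/C(=C\Cc1c(O)cc2occ(-c3ccc(O)cc3)c(=O)c2c1O)CO | target

**Summary**

Total step count: 14. Longest linear sequence: 9 steps (prenyl acetate 10 to target 26, steps 6 to 14).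

Steps most likely to fail:

Step 13. The photochemical cascade may be diverted by dimerisation of the pyranyl ketene, by photorearrangement of the pyranone, or by stalling at the cyclobutenone if the 6π closure onto the pyranone is slow. The fallback uses only known chemistry: ring A is taken from a preformed isoflavone and the chain is attached by cross-coupling; it sets out from bromide 14 and returns at 25. Commercial genistein would be silylated at O7 and O4' (i-Pr3SiCl, imidazole, DMF; the chelated 5-OH stays free) to 5-hydroxy-7-(triisopropylsilyloxy)-3-[4-(triisopropylsilyloxy)phenyl]-4H-chromen-4-one F1. Iodination ortho to the free 5-OH with benzyltrimethylammonium dichloroiodate and CaCO3 in CH2Cl2/MeOH would give 5-hydroxy-6-iodo-7-(triisopropylsilyloxy)-3-[4-(triisopropylsilyloxy)phenyl]-4H-chromen-4-one F2. Bromide 14 would be converted with Bu3SnLi (THF, −78 °C) into (E)-tributyl[4-(tert-butyldimethylsilyloxy)-3-methylbut-2-enyl]stannane F3. Stille coupling of F2 with F3 (Pd(PPh3)4, CuI, DMF, 80 °C), which joins allyl stannanes mainly at the tin-bearing carbon, would deliver 25.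

Step 12. Deprotonation of the skipped enyne may lead to prototropic isomerisation, oxygen transfer to the acetylide may stall, or the ynol ether may be lost on purification. The fallback makes the same ynolate by reductive lithiation of an α,α-dibromo ester, without passing through the acetylide; it sets out from bromide 14 and returns at ynolate 19, and so at 20. Alkylation of the lithium enolate of ethyl acetate (LiN(i-Pr)2, THF, −78 °C) with 14 would give ethyl (E)-6-(tert-butyldimethylsilyloxy)-5-methylhex-4-enoate F4. Two successive enolate brominations (LiN(i-Pr)2, then CBr4, −78 °C) would give ethyl (E)-2-bromo-6-(tert-butyldimethylsilyloxy)-5-methylhex-4-enoate F5 and then ethyl (E)-2,2-dibromo-6-(tert-butyldimethylsilyloxy)-5-methylhex-4-enoate F6. Treatment of F6 with t-BuLi (4 equiv, THF, −78 to 0 °C) would effect double bromine–lithium exchange and loss of LiOEt to give 19, which is silylated with i-Pr3SiOTf as in step 12.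

Step 5. Diazomethane may add across the doubly activated C2=C3 bond of the acyl pyranone, or the acid chloride may degrade before acylation. The fallback installs the diazo group by detrifluoroacetylative diazo transfer to a methyl ketone; it sets out from alcohol 5 and returns at 9. MnO2 in CH2Cl2 would oxidise 5 to aldehyde 6, isolated this time. MeMgBr (THF, −78 °C) would add to the aldehyde to give 2-(1-hydroxyethyl)-5-[4-(triisopropylsilyloxy)phenyl]-4H-pyran-4-one F7, and Dess–Martin periodinane would give 2-acetyl-5-[4-(triisopropylsilyloxy)phenyl]-4H-pyran-4-one F8. Enolisation with LiN(SiMe3)2 and acylation with CF3CO2CH2CF3 (THF, −78 °C) would give 4,4,4-trifluoro-1-{4-oxo-5-[4-(triisopropylsilyloxy)phenyl]-4H-pyran-2-yl}butane-1,3-dione F9. Without isolation, F9 would be treated with MsN3, Et3N and water in MeCN to give 9.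

**Further compounds**

F1 | step 13 | 5-hydroxy-7-(triisopropylsilyloxy)-3-[4-(triisopropylsilyloxy)phenyl]-4H-chromen-4-one | CC(C)[Si](Oc1ccc(-c2coc3cc(O[Si](C(C)C)(C(C)C)C(C)C)cc(O)c3c2=O)cc1)(C(C)C)C(C)C
F2 | step 13 | 5-hydroxy-6-iodo-7-(triisopropylsilyloxy)-3-[4-(triisopropylsilyloxy)phenyl]-4H-chromen-4-one | CC(C)[Si](Oc1ccc(-c2coc3cc(O[Si](C(C)C)(C(C)C)C(C)C)c(I)c(O)c3c2=O)cc1)(C(C)C)C(C)C
F3 | step 13 | (E)-tributyl[4-(tert-butyldimethylsilyloxy)-3-methylbut-2-enyl]stannane | C/C(=C\C[Sn](CCCC)(CCCC)CCCC)CO[Si](C)(C)C(C)(C)C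
F4 | step 12 | ethyl (E)-6-(tert-butyldimethylsilyloxy)-5-methylhex-4-enoate | CCOC(=O)CC/C=C(\C)CO[Si](C)(C)C(C)(C)C
F5 | step 12 | ethyl (E)-2-bromo-6-(tert-butyldimethylsilyloxy)-5-methylhex-4-enoate (racemic) | CCOC(=O)C(Br)C/C=C(\C)CO[Si](C)(C)C(C)(C)C
F6 | step 12 | ethyl (E)-2,2-dibromo-6-(tert-butyldimethylsilyloxy)-5-methylhex-4-enoate | CCOC(=O)C(Br)(Br)C/C=C(\C)CO[Si](C)(C)C(C)(C)C
F7 | step 5 | 2-(1-hydroxyethyl)-5-[4-(triisopropylsilyloxy)phenyl]-4H-pyran-4-one (racemic) | CC(O)c1cc(=O)c(-c2ccc(O[Si](C(C)C)(C(C)C)C(C)C)cc2)co1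
F8 | step 5 | 2-acetyl-5-[4-(triisopropylsilyloxy)phenyl]-4H-pyran-4-one | CC(=O)c1cc(=O)c(-c2ccc(O[Si](C(C)C)(C(C)C)C(C)C)cc2)co1
F9 | step 5 | 4,4,4-trifluoro-1-{4-oxo-5-[4-(triisopropylsilyloxy)phenyl]-4H-pyran-2-yl}butane-1,3-dione | O=C(CC(=O)C(F)(F)F)c1cc(=O)c(-c2ccc(O[Si](C(C)C)(C(C)C)C(C)C)cc2)co1
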